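The target holds two dihydrofuran rings, ring D (O1, C2, C3, C3a, C7a; fused to ring B) and ring E (fused to ring C). In each, C2 bears an aryl group and C3 the CH2OH carbon, trans. Both bonds are therefore cut back to a benzofuran C2=C3 bond. The key step joins a 5-chloro-7-methoxybenzofuran-2-yl pinacol boronate, the ring A aryllithium and allyl acetate: C3 of the resulting boronate attacks a chiral allylpalladium complex while ring A shifts from boron to C2, anti. One operation gives two C–C bonds and both stereocentres of ring D; boron later becomes hydrogen and allyl becomes CH2OH. A second round builds ring E.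

Key step: step 5

Remarks on the design (assumptions included)
- Ring letters: ring A is the 4-hydroxy-3-methoxyphenyl ring, ring B the central benzene ring, ring C the benzene ring carrying the propenol chain, ring D the dihydrofuran ring fused to ring B, ring E the dihydrofuran ring fused to ring C. Unit 1 is rings A, B and D; unit 2 is rings C and E. MOM = methoxymethyl, TBS = tert-butyldimethylsilyl, Bpin = 4,4,5,5-tetramethyl-1,3,2-dioxaborolan-2-yl.
- Stereochemical check: anti addition of ring A and allyl across C2=C3, followed by replacement of boron by hydrogen with retention, gives the trans (2S,3R) ring of the target; no structure needed correction. The C3 descriptor is S while C3 carries allyl, propenyl, formyl or an ester and R once it carries CH2OH or CH2OTBS; the spatial arrangement does not change.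
- Halogen at C5 of the benzofuran: chlorine is used. An aryl chloride is inert to zerovalent palladium at room temperature and to the aryllithium, so the key step has no competing oxidative addition; the chloride is later turned into a boronate (unit 1) or a cinnamate (unit 2).
- Ring A phenol: a MOM ether is used, not a silyl ether. The C–B to C–H exchange uses fluoride, which would strip a silyl ether and leave a para-phenoxide able to open ring D through a quinone methide.
- Ligand: the H8-BINAP enantiomer that gives the (2S,3S) boronate is the one used. The sense of induction must be confirmed on the first run.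

Step 1
Reactants: 1 5-chloro-2-hydroxy-3-methoxybenzaldehyde; 2 ethyl bromoacetate
Product: 4 2-(4-chloro-2-formyl-6-methoxyphenoxy)acetic acid, via ethyl aryloxyacetate 3 (not isolated)
Conditions: K2CO3, DMF, 50 °C; then aq NaOH, rt; then aq HCl
Reagents that add atoms: sodium hydroxide, [Na+].[OH-]
Why: Williamson O-alkylation of the phenoxide by the primary α-bromo ester followed by saponification in the same pot should give the acid, the aldehyde being inert to these mild bases.

Step 2
Reactants: 4 2-(4-chloro-2-formyl-6-methoxyphenoxy)acetic acid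
Product: 5 5-chloro-7-methoxybenzofuran
Conditions: NaOAc, Ac2O, AcOH, reflux
Reagents that add atoms: none
Why: Perkin-type cyclodehydration of an o-formylphenoxyacetic acid: the mixed-anhydride enolate adds to the neighbouring aldehyde and the β-lactone formed loses CO2 to give the aromatic furan ring.

Step 3
Reactants: 5 5-chloro-7-methoxybenzofuran
Product: 6 2-(5-chloro-7-methoxybenzofuran-2-yl)-4,4,5,5-tetramethyl-1,3,2-dioxaborolane
Conditions: [Ir(OMe)(cod)]2 (1.5 mol%), 4,4′-di-tert-butyl-2,2′-bipyridine (3 mol%), B2pin2 (0.6 equiv), THF, rt to 50 °C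
Reagents that add atoms: bis(pinacolato)diboron, CC1(C)OB(OC1(C)C)B1OC(C)(C)C(C)(C)O1
Why: Iridium-catalysed C–H borylation of a benzofuran takes place at the furan C2–H, while the benzo C–H bonds at C4 and C6 are each flanked by a substituent and the C–Cl bond is not touched.

Step 4
Reactants: 7 4-bromo-2-methoxyphenol
Product: 8 4-bromo-2-methoxy-1-(methoxymethoxy)benzene
Conditions: MOMCl, i-Pr2NEt, CH2Cl2, 0 °C to rt
Reagents that add atoms: chloromethyl methyl ether, COCCl
Why: Routine O-alkylation of the phenol gives an acetal protecting group that is stable to organolithiums, zerovalent palladium and fluoride.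

Step 5
Reactants: 8 4-bromo-2-methoxy-1-(methoxymethoxy)benzene; 6 2-(5-chloro-7-methoxybenzofuran-2-yl)-4,4,5,5-tetramethyl-1,3,2-dioxaborolane; 9 allyl acetate
Product: 12 (2S,3S)-3-allyl-5-chloro-7-methoxy-2-[3-methoxy-4-(methoxymethoxy)phenyl]-2-(4,4,5,5-tetramethyl-1,3,2-dioxaborolan-2-yl)-2,3-dihydrobenzofuran, via aryllithium 10 (not isolated), via lithium boronate complex 11 (not isolated)
Conditions: 8, t-BuLi (2.1 equiv), THF, −78 °C; then 6, −78 to 0 °C; then Pd2(dba)3 (2.5 mol%), H8-BINAP (6 mol%) of the enantiomeric series that gives (2S,3S)-12, 9 (1.5 equiv), THF, 0 °C to rt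
Reagents that add atoms: none
Why: Proposed new method: aryllithium 10 adds to the boron of 6 to give the tetracoordinate boronate 11, whose furan C3 is now electron-rich enough to attack the cationic allyl complex of divalent palladium generated from 9 and the zerovalent palladium–bisphosphine catalyst, and as the C3–CH2 bond forms ring A shifts from boron to C2 antiperiplanar to the incoming allyl group, which breaks the furan aromaticity and leaves boron on C2. The closest known reaction type is the palladium-catalysed enantioselective three-component coupling of indol-2-yl boronate complexes with allylic acetates through 1,2-boronate migration, and the benzofuran-2-yl boronate is its oxygen analogue, with the ring oxygen taking the role of nitrogen in supporting the charge that develops at C2. No ring is closed; the existing furan ring is only dearomatised. The C3 stereocentre is set by the chiral bisphosphine on the allylpalladium electrophile, which selects one face of C3, and the C2 stereocentre follows from it because the migration is concerted and anti. The step needs anti addition across C2=C3, one enantioface of C3 and attack at C3 in preference to transfer of an aryl group from boron to palladium: the first is secured by the stereoelectronics of the shift, the second by the ligand, and the third by the electron-rich 7-methoxybenzofuran boronate in combination with a chelating bisphosphine, while the C5–Cl bond is inert to zerovalent palladium at room temperature.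

Step 6
Reactants: 12 (2S,3S)-3-allyl-5-chloro-7-methoxy-2-[3-methoxy-4-(methoxymethoxy)phenyl]-2-(4,4,5,5-tetramethyl-1,3,2-dioxaborolan-2-yl)-2,3-dihydrobenzofuran
Product: 13 (2S,3S)-3-allyl-5-chloro-7-methoxy-2-[3-methoxy-4-(methoxymethoxy)phenyl]-2,3-dihydrobenzofuran
Conditions: Bu4NF·3H2O (1.5 equiv), toluene, rt to 45 °C
Reagents that add atoms: none
Why: Fluoride-promoted protodeboronation of a tertiary benzylic pinacol boronate is known to proceed with retention in a non-polar solvent, so the fluoroboronate should be protonated by the hydrate water on the face that carried boron and the anti relationship of aryl and allyl becomes the trans ring; the MOM ether is inert to fluoride.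

Step 7
Reactants: 13 (2S,3S)-3-allyl-5-chloro-7-methoxy-2-[3-methoxy-4-(methoxymethoxy)phenyl]-2,3-dihydrobenzofuran
Product: 14 (2S,3S)-5-chloro-7-methoxy-2-[3-methoxy-4-(methoxymethoxy)phenyl]-3-[(E)-prop-1-en-1-yl]-2,3-dihydrobenzofuran
Conditions: [Ir(cod)(PMePh2)2]PF6 (3 mol%), activated with H2 then purged with argon, THF, rt
Reagents that add atoms: none
Why: Alkene isomerisation by a cationic iridium hydride moves the terminal double bond by one position to the (E)-propenyl group at room temperature and should stop there, leaving the C3–H stereocentre untouched (any Z isomer is cleaved to the same aldehyde in the next step).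

Step 8
Reactants: 14 (2S,3S)-5-chloro-7-methoxy-2-[3-methoxy-4-(methoxymethoxy)phenyl]-3-[(E)-prop-1-en-1-yl]-2,3-dihydrobenzofuran
Product: 16 [(2S,3R)-5-chloro-7-methoxy-2-[3-methoxy-4-(methoxymethoxy)phenyl]-2,3-dihydrobenzofuran-3-yl]methanol, via aldehyde 15 (not isolated)
Conditions: O3 (to consumption of 14), CH2Cl2/MeOH, −78 °C; then NaBH4, −78 to 0 °C
Reagents that add atoms: ozone, O=[O+][O-]
Why: Ozonolysis with reductive NaBH4 work-up cleaves the propenyl group to the C3 aldehyde and reduces it in the cold before it can enolise or open the ring, the alkene reacting far faster with ozone than the alkoxyarenes.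

Step 9
Reactants: 16 [(2S,3R)-5-chloro-7-methoxy-2-[3-methoxy-4-(methoxymethoxy)phenyl]-2,3-dihydrobenzofuran-3-yl]methanol
Product: 17 tert-butyl{[(2S,3R)-5-chloro-7-methoxy-2-[3-methoxy-4-(methoxymethoxy)phenyl]-2,3-dihydrobenzofuran-3-yl]methoxy}dimethylsilane
Conditions: TBSCl, imidazole, DMF, rt
Reagents that add atoms: tert-butyldimethylsilyl chloride, CC(C)(C)[Si](C)(C)Cl
Why: Routine silylation of the primary alcohol removes the only acidic proton before the organolithium step.

Step 10
Reactants: 17 tert-butyl{[(2S,3R)-5-chloro-7-methoxy-2-[3-methoxy-4-(methoxymethoxy)phenyl]-2,3-dihydrobenzofuran-3-yl]methoxy}dimethylsilane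
Product: 18 tert-butyl{[(2S,3R)-7-methoxy-2-[3-methoxy-4-(methoxymethoxy)phenyl]-5-(4,4,5,5-tetramethyl-1,3,2-dioxaborolan-2-yl)-2,3-dihydrobenzofuran-3-yl]methoxy}dimethylsilane
Conditions: Pd2(dba)3 (2 mol%), XPhos (8 mol%), B2pin2 (1.5 equiv), KOAc (3 equiv), 1,4-dioxane, 100 °C
Reagents that add atoms: bis(pinacolato)diboron, CC1(C)OB(OC1(C)C)B1OC(C)(C)C(C)(C)O1
Why: Miyaura borylation of an electron-rich aryl chloride with a zerovalent palladium–dialkylbiarylphosphine catalyst is established, and KOAc is too weak a base to harm the silyl ether, the acetal or the stereocentres.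

Step 11
Reactants: 5 5-chloro-7-methoxybenzofuran; 18 tert-butyl{[(2S,3R)-7-methoxy-2-[3-methoxy-4-(methoxymethoxy)phenyl]-5-(4,4,5,5-tetramethyl-1,3,2-dioxaborolan-2-yl)-2,3-dihydrobenzofuran-3-yl]methoxy}dimethylsilane; 9 allyl acetate
Product: 21 (2S,3S)-3-allyl-2-[(2S,3R)-3-{[(tert-butyldimethylsilyl)oxy]methyl}-7-methoxy-2-[3-methoxy-4-(methoxymethoxy)phenyl]-2,3-dihydrobenzofuran-5-yl]-5-chloro-7-methoxy-2-(4,4,5,5-tetramethyl-1,3,2-dioxaborolan-2-yl)-2,3-dihydrobenzofuran, via 2-lithiobenzofuran 19 (not isolated), via lithium boronate complex 20 (not isolated)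
Conditions: 5 (1.15 equiv), n-BuLi (1.1 equiv), THF, −78 °C; then 18, −78 to 0 °C; then Pd2(dba)3 (2.5 mol%), H8-BINAP (6 mol%) of the handedness required for 21, 9 (1.5 equiv), THF, 0 °C to rt
Reagents that add atoms: none
Why: Proposed new method: the same dearomative three-component coupling as in step 5, with the boronate complex 20 assembled from the other side (C2 deprotonation of the benzofuran by n-BuLi, then addition of 19 to aryl boronate 18), so that C3 of ring C's furan attacks the allylpalladium complex while the ring B aryl group shifts from boron to C2 anti to the allyl group; the ligand again selects the face of C3 under catalyst control because the stereocentres of unit 1 are remote, and the closest known reaction type is the indol-2-yl boronate coupling named in step 5.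

Step 12
Reactants: 21 (2S,3S)-3-allyl-2-[(2S,3R)-3-{[(tert-butyldimethylsilyl)oxy]methyl}-7-methoxy-2-[3-methoxy-4-(methoxymethoxy)phenyl]-2,3-dihydrobenzofuran-5-yl]-5-chloro-7-methoxy-2-(4,4,5,5-tetramethyl-1,3,2-dioxaborolan-2-yl)-2,3-dihydrobenzofuran
Product: 22 [(2S,3R)-5-[(2S,3S)-3-allyl-5-chloro-7-methoxy-2,3-dihydrobenzofuran-2-yl]-7-methoxy-2-[3-methoxy-4-(methoxymethoxy)phenyl]-2,3-dihydrobenzofuran-3-yl]methanol
Conditions: Bu4NF·3H2O (4 equiv), toluene/THF, rt to 40 °C
Reagents that add atoms: none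
Why: The stereoretentive fluoride-promoted protodeboronation of step 6 replaces the boron at C2 of ring E by hydrogen, and the excess fluoride removes the TBS ether (fluoride desilylation), which is no longer needed.

Step 13
Reactants: 22 [(2S,3R)-5-[(2S,3S)-3-allyl-5-chloro-7-methoxy-2,3-dihydrobenzofuran-2-yl]-7-methoxy-2-[3-methoxy-4-(methoxymethoxy)phenyl]-2,3-dihydrobenzofuran-3-yl]methanol
Product: 23 [(2S,3R)-5-[(2S,3S)-5-chloro-7-methoxy-3-[(E)-prop-1-en-1-yl]-2,3-dihydrobenzofuran-2-yl]-7-methoxy-2-[3-methoxy-4-(methoxymethoxy)phenyl]-2,3-dihydrobenzofuran-3-yl]methanol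
Conditions: [Ir(cod)(PMePh2)2]PF6 (5 mol%), activated with H2 then purged with argon, THF, rt
Reagents that add atoms: none
Why: The iridium hydride alkene isomerisation of step 7 should tolerate the free primary alcohol and again move the double bond by one position only.

Step 14
Reactants: 23 [(2S,3R)-5-[(2S,3S)-5-chloro-7-methoxy-3-[(E)-prop-1-en-1-yl]-2,3-dihydrobenzofuran-2-yl]-7-methoxy-2-[3-methoxy-4-(methoxymethoxy)phenyl]-2,3-dihydrobenzofuran-3-yl]methanol
Product: 25 [(2S,3R)-5-chloro-2-[(2S,3R)-3-(hydroxymethyl)-7-methoxy-2-[3-methoxy-4-(methoxymethoxy)phenyl]-2,3-dihydrobenzofuran-5-yl]-7-methoxy-2,3-dihydrobenzofuran-3-yl]methanol, via aldehyde 24 (not isolated)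
Conditions: O3 (to consumption of 23), CH2Cl2/MeOH, −78 °C; then NaBH4, −78 to 0 °C
Reagents that add atoms: ozone, O=[O+][O-]
Why: Ozonolysis with reductive NaBH4 work-up, as in step 8, cuts the propenyl group down to CH2OH; no other alkene is present at this stage because the ring C side chain is installed afterwards.

Step 15
Reactants: 25 [(2S,3R)-5-chloro-2-[(2S,3R)-3-(hydroxymethyl)-7-methoxy-2-[3-methoxy-4-(methoxymethoxy)phenyl]-2,3-dihydrobenzofuran-5-yl]-7-methoxy-2,3-dihydrobenzofuran-3-yl]methanol; 26 methyl acrylate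
Product: 27 methyl (E)-3-[(2S,3R)-3-(hydroxymethyl)-2-[(2S,3R)-3-(hydroxymethyl)-7-methoxy-2-[3-methoxy-4-(methoxymethoxy)phenyl]-2,3-dihydrobenzofuran-5-yl]-7-methoxy-2,3-dihydrobenzofuran-5-yl]prop-2-enoate
Conditions: 26 (3 equiv), Pd2(dba)3 (2.5 mol%), [(t-Bu)3PH]BF4 (10 mol%), Cy2NMe (1.5 equiv), 1,4-dioxane, 100 °C
Reagents that add atoms: none
Why: Mizoroki–Heck reaction of an electron-rich aryl chloride with an acrylate is established with the zerovalent palladium–tri-tert-butylphosphine catalyst, β-hydride elimination gives the (E)-cinnamate, and free alcohols are tolerated.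

Step 16
Reactants: 27 methyl (E)-3-[(2S,3R)-3-(hydroxymethyl)-2-[(2S,3R)-3-(hydroxymethyl)-7-methoxy-2-[3-methoxy-4-(methoxymethoxy)phenyl]-2,3-dihydrobenzofuran-5-yl]-7-methoxy-2,3-dihydrobenzofuran-5-yl]prop-2-enoate
Product: 28 methyl (E)-3-[(2S,3R)-2-[(2S,3R)-2-(4-hydroxy-3-methoxyphenyl)-3-(hydroxymethyl)-7-methoxy-2,3-dihydrobenzofuran-5-yl]-3-(hydroxymethyl)-7-methoxy-2,3-dihydrobenzofuran-5-yl]prop-2-enoate
Conditions: HCl (catalytic), MeOH/THF, rt to 40 °C
Reagents that add atoms: none
Why: Acid-catalysed acetal exchange with methanol (MOM cleavage) frees the phenol while no acid-labile allylic alcohol is yet present, and any reversible opening of ring D at the p-hydroxybenzylic C2 returns the more stable trans ring.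

Step 17
Reactants: 28 methyl (E)-3-[(2S,3R)-2-[(2S,3R)-2-(4-hydroxy-3-methoxyphenyl)-3-(hydroxymethyl)-7-methoxy-2,3-dihydrobenzofuran-5-yl]-3-(hydroxymethyl)-7-methoxy-2,3-dihydrobenzofuran-5-yl]prop-2-enoate
Product: 29 (E)-3-[(2S,3R)-2-[(2S,3R)-2-(4-hydroxy-3-methoxyphenyl)-3-(hydroxymethyl)-7-methoxy-2,3-dihydrobenzofuran-5-yl]-3-(hydroxymethyl)-7-methoxy-2,3-dihydrobenzofuran-5-yl]prop-2-en-1-ol
Conditions: i-Bu2AlH (8 equiv), THF/CH2Cl2, −78 to −20 °C; then aqueous potassium sodium tartrate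
Reagents that add atoms: none
Why: 1,2-Reduction of the α,β-unsaturated ester by excess i-Bu2AlH in the cold should give the (E)-allylic alcohol without touching the alkene, the phenol and the two alcohols only consuming hydride.

Compound list
1 | 5-chloro-2-hydroxy-3-methoxybenzaldehyde (5-chloro-o-vanillin) | COc1cc(Cl)cc(C=O)c1O | starting material
2 | ethyl bromoacetate | CCOC(=O)CBr | starting material
3 | ethyl 2-(4-chloro-2-formyl-6-methoxyphenoxy)acetate | CCOC(=O)COc1c(C=O)cc(Cl)cc1OC | intermediate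
4 | 2-(4-chloro-2-formyl-6-methoxyphenoxy)acetic acid | OC(=O)COc1c(C=O)cc(Cl)cc1OC | intermediate
5 | 5-chloro-7-methoxybenzofuran | COc1cc(Cl)cc2ccoc12 | intermediate
6 | 2-(5-chloro-7-methoxybenzofuran-2-yl)-4,4,5,5-tetramethyl-1,3,2-dioxaborolane | COc1cc(Cl)cc2cc(B3OC(C)(C)C(C)(C)O3)oc12 | intermediate
7 | 4-bromo-2-methoxyphenol | COc1cc(Br)ccc1O | starting material
8 | 4-bromo-2-methoxy-1-(methoxymethoxy)benzene | COCOc1ccc(Br)cc1OC | intermediate
9 | allyl acetate | C=CCOC(C)=O | starting material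
10 | [3-methoxy-4-(methoxymethoxy)phenyl]lithium | [Li]c1ccc(OCOC)c(OC)c1 | intermediate
11 | lithium (5-chloro-7-methoxybenzofuran-2-yl)[3-methoxy-4-(methoxymethoxy)phenyl](pinacolato)borate | [Li+].COCOc1ccc(cc1OC)[B-]2(OC(C)(C)C(C)(C)O2)c3cc4cc(Cl)cc(OC)c4o3 | intermediate
12 | (2S,3S)-3-allyl-5-chloro-7-methoxy-2-[3-methoxy-4-(methoxymethoxy)phenyl]-2-(4,4,5,5-tetramethyl-1,3,2-dioxaborolan-2-yl)-2,3-dihydrobenzofuran (aryl and allyl anti) | COc1cc([C@@]2(B7OC(C)(C)C(C)(C)O7)Oc3c(OC)cc(Cl)cc3[C@@H]2CC=C)ccc1OCOC | intermediate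
13 | (2S,3S)-3-allyl-5-chloro-7-methoxy-2-[3-methoxy-4-(methoxymethoxy)phenyl]-2,3-dihydrobenzofuran (trans) | COc1cc([C@H]2Oc3c(OC)cc(Cl)cc3[C@@H]2CC=C)ccc1OCOC | intermediate
14 | (2S,3S)-5-chloro-7-methoxy-2-[3-methoxy-4-(methoxymethoxy)phenyl]-3-[(E)-prop-1-en-1-yl]-2,3-dihydrobenzofuran | COc1cc([C@H]2Oc3c(OC)cc(Cl)cc3[C@@H]2/C=C/C)ccc1OCOC | intermediate
15 | (2S,3S)-5-chloro-7-methoxy-2-[3-methoxy-4-(methoxymethoxy)phenyl]-2,3-dihydrobenzofuran-3-carbaldehyde | COc1cc([C@H]2Oc3c(OC)cc(Cl)cc3[C@@H]2C=O)ccc1OCOC | intermediate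
16 | [(2S,3R)-5-chloro-7-methoxy-2-[3-methoxy-4-(methoxymethoxy)phenyl]-2,3-dihydrobenzofuran-3-yl]methanol | COc1cc([C@H]2Oc3c(OC)cc(Cl)cc3[C@@H]2CO)ccc1OCOC | intermediate
17 | tert-butyl{[(2S,3R)-5-chloro-7-methoxy-2-[3-methoxy-4-(methoxymethoxy)phenyl]-2,3-dihydrobenzofuran-3-yl]methoxy}dimethylsilane | COc1cc([C@H]2Oc3c(OC)cc(Cl)cc3[C@@H]2CO[Si](C)(C)C(C)(C)C)ccc1OCOC | intermediate
18 | tert-butyl{[(2S,3R)-7-methoxy-2-[3-methoxy-4-(methoxymethoxy)phenyl]-5-(4,4,5,5-tetramethyl-1,3,2-dioxaborolan-2-yl)-2,3-dihydrobenzofuran-3-yl]methoxy}dimethylsilane | COc1cc([C@H]2Oc3c(OC)cc(B4OC(C)(C)C(C)(C)O4)cc3[C@@H]2CO[Si](C)(C)C(C)(C)C)ccc1OCOC | intermediate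
19 | (5-chloro-7-methoxybenzofuran-2-yl)lithium | [Li]c1cc2cc(Cl)cc(OC)c2o1 | intermediate
20 | lithium (5-chloro-7-methoxybenzofuran-2-yl)[(2S,3R)-3-{[(tert-butyldimethylsilyl)oxy]methyl}-7-methoxy-2-[3-methoxy-4-(methoxymethoxy)phenyl]-2,3-dihydrobenzofuran-5-yl](pinacolato)borate | [Li+].COc1cc([C@H]2Oc3c(OC)cc([B-]4(OC(C)(C)C(C)(C)O4)c5cc6cc(Cl)cc(OC)c6o5)cc3[C@@H]2CO[Si](C)(C)C(C)(C)C)ccc1OCOC | intermediate
21 | (2S,3S)-3-allyl-2-[(2S,3R)-3-{[(tert-butyldimethylsilyl)oxy]methyl}-7-methoxy-2-[3-methoxy-4-(methoxymethoxy)phenyl]-2,3-dihydrobenzofuran-5-yl]-5-chloro-7-methoxy-2-(4,4,5,5-tetramethyl-1,3,2-dioxaborolan-2-yl)-2,3-dihydrobenzofuran | COc1cc([C@H]2Oc3c(OC)cc([C@@]4(B5OC(C)(C)C(C)(C)O5)Oc6c(OC)cc(Cl)cc6[C@@H]4CC=C)cc3[C@@H]2CO[Si](C)(C)C(C)(C)C)ccc1OCOC | intermediate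
22 | [(2S,3R)-5-[(2S,3S)-3-allyl-5-chloro-7-methoxy-2,3-dihydrobenzofuran-2-yl]-7-methoxy-2-[3-methoxy-4-(methoxymethoxy)phenyl]-2,3-dihydrobenzofuran-3-yl]methanol | COc1cc([C@H]2Oc3c(OC)cc([C@H]4Oc5c(OC)cc(Cl)cc5[C@@H]4CC=C)cc3[C@@H]2CO)ccc1OCOC | intermediate
23 | [(2S,3R)-5-[(2S,3S)-5-chloro-7-methoxy-3-[(E)-prop-1-en-1-yl]-2,3-dihydrobenzofuran-2-yl]-7-methoxy-2-[3-methoxy-4-(methoxymethoxy)phenyl]-2,3-dihydrobenzofuran-3-yl]methanol | COc1cc([C@H]2Oc3c(OC)cc([C@H]4Oc5c(OC)cc(Cl)cc5[C@@H]4/C=C/C)cc3[C@@H]2CO)ccc1OCOC | intermediate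
24 | (2S,3S)-5-chloro-2-[(2S,3R)-3-(hydroxymethyl)-7-methoxy-2-[3-methoxy-4-(methoxymethoxy)phenyl]-2,3-dihydrobenzofuran-5-yl]-7-methoxy-2,3-dihydrobenzofuran-3-carbaldehyde | COc1cc([C@H]2Oc3c(OC)cc([C@H]4Oc5c(OC)cc(Cl)cc5[C@@H]4C=O)cc3[C@@H]2CO)ccc1OCOC | intermediate
25 | [(2S,3R)-5-chloro-2-[(2S,3R)-3-(hydroxymethyl)-7-methoxy-2-[3-methoxy-4-(methoxymethoxy)phenyl]-2,3-dihydrobenzofuran-5-yl]-7-methoxy-2,3-dihydrobenzofuran-3-yl]methanol | COc1cc([C@H]2Oc3c(OC)cc([C@H]4Oc5c(OC)cc(Cl)cc5[C@@H]4CO)cc3[C@@H]2CO)ccc1OCOC | intermediate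
26 | methyl acrylate | C=CC(=O)OC | starting material
27 | methyl (E)-3-[(2S,3R)-3-(hydroxymethyl)-2-[(2S,3R)-3-(hydroxymethyl)-7-methoxy-2-[3-methoxy-4-(methoxymethoxy)phenyl]-2,3-dihydrobenzofuran-5-yl]-7-methoxy-2,3-dihydrobenzofuran-5-yl]prop-2-enoate | COc1cc([C@H]2Oc3c(OC)cc([C@H]4Oc5c(OC)cc(/C=C/C(=O)OC)cc5[C@@H]4CO)cc3[C@@H]2CO)ccc1OCOC | intermediate
28 | methyl (E)-3-[(2S,3R)-2-[(2S,3R)-2-(4-hydroxy-3-methoxyphenyl)-3-(hydroxymethyl)-7-methoxy-2,3-dihydrobenzofuran-5-yl]-3-(hydroxymethyl)-7-methoxy-2,3-dihydrobenzofuran-5-yl]prop-2-enoate | COc1cc([C@H]2Oc3c(OC)cc([C@H]4Oc5c(OC)cc(/C=C/C(=O)OC)cc5[C@@H]4CO)cc3[C@@H]2CO)ccc1O | intermediate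
29 | (E)-3-[(2S,3R)-2-[(2S,3R)-2-(4-hydroxy-3-methoxyphenyl)-3-(hydroxymethyl)-7-methoxy-2,3-dihydrobenzofuran-5-yl]-3-(hydroxymethyl)-7-methoxy-2,3-dihydrobenzofuran-5-yl]prop-2-en-1-ol (CNP0250921.2) | COc1cc([C@H]2Oc3c(OC)cc([C@H]4Oc5c(OC)cc(/C=C/CO)cc5[C@@H]4CO)cc3[C@@H]2CO)ccc1O | target

Total step count: 17. Longest linear sequence: 16 steps (steps 1 to 3, then 5 to 17); step 4 is the only step off this line, and benzofuran 5 re-enters at step 11.

Steps most likely to fail

1. Step 5. What may go wrong: the boronate may hand an aryl group to palladium, so that plain allyl–arene cross-coupling takes over from attack at C3, or the ligand may discriminate the two faces of C3 poorly. The fallback uses known chemistry, an enantioselective dirhodium-carbenoid insertion into a benzylic ether C–H bond; it sets out from 6 and 8 and comes back to the route at 16.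
   - Boronate 6 is oxidised (NaBO3·4H2O, THF/H2O, then dilute HCl) to 5-chloro-7-methoxybenzofuran-2(3H)-one F1, and acid-catalysed methanolysis (MeOH, catalytic H2SO4, reflux) opens it to methyl 2-(5-chloro-2-hydroxy-3-methoxyphenyl)acetate F2.
   - Aryllithium 10, made from 8 as in step 5, is quenched with paraformaldehyde to give [3-methoxy-4-(methoxymethoxy)phenyl]methanol F3.
   - Mitsunobu etherification of F2 with F3 (PPh3, diisopropyl azodicarboxylate, THF) gives methyl 2-[5-chloro-3-methoxy-2-{[3-methoxy-4-(methoxymethoxy)phenyl]methoxy}phenyl]acetate F4, and diazo transfer (4-acetamidobenzenesulfonyl azide, DBU, MeCN) gives the aryldiazoacetate F5.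
   - Dirhodium tetrakis[N-phthaloyl-(R)-tert-leucinate], Rh2(R-PTTL)4, in toluene at −60 °C (catalyst enantiomer chosen so that C2 becomes S) should insert the carbenoid into the benzylic ether C–H bond and give the cis ester methyl (2S,3R)-5-chloro-7-methoxy-2-[3-methoxy-4-(methoxymethoxy)phenyl]-2,3-dihydrobenzofuran-3-carboxylate F6.
   - NaOMe in MeOH epimerises C3 to the trans ester methyl (2S,3S)-5-chloro-7-methoxy-2-[3-methoxy-4-(methoxymethoxy)phenyl]-2,3-dihydrobenzofuran-3-carboxylate F7, and LiBH4 in THF reduces F7 to alcohol 16.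

2. Step 11. What may go wrong: the same loss of chemoselectivity or face selectivity as in step 5, now on a larger aryl group, or incomplete formation of the boronate complex from the lithiated benzofuran. The fallback applies the same known carbenoid C–H insertion to unit 1; it sets out from 17 and comes back at 25.
   - Aryl chloride 17 is hydroxymethylated by Suzuki–Miyaura coupling with K[AcOCH2BF3] (Pd(dba)2, RuPhos, Na2CO3, dioxane/H2O, 100 °C; the acetate is hydrolysed in the flask) to [(2S,3R)-3-{[(tert-butyldimethylsilyl)oxy]methyl}-7-methoxy-2-[3-methoxy-4-(methoxymethoxy)phenyl]-2,3-dihydrobenzofuran-5-yl]methanol F8.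
   - Mitsunobu etherification of phenol F2 (made as in the fallback for step 5) with F8 gives the aryl benzyl ether F9, and diazo transfer gives the aryldiazoacetate F10.
   - Rh2(R-PTTL)4-catalysed insertion into the benzylic ether C–H bond gives the cis ring E ester F11, and NaOMe in MeOH epimerises it to the trans ring E ester F12.
   - LiBH4 gives the mono-silylated diol F13, and Bu4NF in THF removes the TBS group to give diol 25.

3. Step 6. What may go wrong: protonation of the C2 boronate without clean retention, so that the aryl and allyl groups end up cis, the face anti to the allyl group being the less hindered one. The fallback replaces kinetic stereoretention by thermodynamic control at C2; it sets out from 12 and comes back at 13.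
   - The C–B bond of 12 is cleaved with fluoride without regard to the stereochemical outcome, giving the C2 epimer (2R,3S)-3-allyl-5-chloro-7-methoxy-2-[3-methoxy-4-(methoxymethoxy)phenyl]-2,3-dihydrobenzofuran F14, alone or mixed with 13.
   - Because C2 is a p-alkoxybenzylic ether carbon, a catalytic amount of BF3·OEt2 in CH2Cl2 at −20 °C should reversibly open the C2–O1 bond to the benzylic cation and reclose it to the more stable trans isomer 13. C3, which the key step set, is not touched.

Further compounds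
F1 | step 5 | 5-chloro-7-methoxybenzofuran-2(3H)-one | COc1cc(Cl)cc2CC(=O)Oc12
F2 | step 5 | methyl 2-(5-chloro-2-hydroxy-3-methoxyphenyl)acetate | COC(=O)Cc1cc(Cl)cc(OC)c1O
F3 | step 5 | [3-methoxy-4-(methoxymethoxy)phenyl]methanol | COCOc1ccc(CO)cc1OC
F4 | step 5 | methyl 2-[5-chloro-3-methoxy-2-{[3-methoxy-4-(methoxymethoxy)phenyl]methoxy}phenyl]acetate | COC(=O)Cc1cc(Cl)cc(OC)c1OCc1ccc(OCOC)c(OC)c1
F5 | step 5 | methyl 2-[5-chloro-3-methoxy-2-{[3-methoxy-4-(methoxymethoxy)phenyl]methoxy}phenyl]-2-diazoacetate | COC(=O)C(=[N+]=[N-])c1cc(Cl)cc(OC)c1OCc1ccc(OCOC)c(OC)c1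
F6 | step 5 | methyl (2S,3R)-5-chloro-7-methoxy-2-[3-methoxy-4-(methoxymethoxy)phenyl]-2,3-dihydrobenzofuran-3-carboxylate (cis) | COc1cc([C@H]2Oc3c(OC)cc(Cl)cc3[C@H]2C(=O)OC)ccc1OCOC
F7 | step 5 | methyl (2S,3S)-5-chloro-7-methoxy-2-[3-methoxy-4-(methoxymethoxy)phenyl]-2,3-dihydrobenzofuran-3-carboxylate (trans) | COc1cc([C@H]2Oc3c(OC)cc(Cl)cc3[C@@H]2C(=O)OC)ccc1OCOC
F8 | step 11 | [(2S,3R)-3-{[(tert-butyldimethylsilyl)oxy]methyl}-7-methoxy-2-[3-methoxy-4-(methoxymethoxy)phenyl]-2,3-dihydrobenzofuran-5-yl]methanol | COc1cc([C@H]2Oc3c(OC)cc(CO)cc3[C@@H]2CO[Si](C)(C)C(C)(C)C)ccc1OCOC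
F9 | step 11 | methyl 2-[2-{[(2S,3R)-3-{[(tert-butyldimethylsilyl)oxy]methyl}-7-methoxy-2-[3-methoxy-4-(methoxymethoxy)phenyl]-2,3-dihydrobenzofuran-5-yl]methoxy}-5-chloro-3-methoxyphenyl]acetate | COc1cc([C@H]2Oc3c(OC)cc(COc4c(OC)cc(Cl)cc4CC(=O)OC)cc3[C@@H]2CO[Si](C)(C)C(C)(C)C)ccc1OCOC
F10 | step 11 | methyl 2-[2-{[(2S,3R)-3-{[(tert-butyldimethylsilyl)oxy]methyl}-7-methoxy-2-[3-methoxy-4-(methoxymethoxy)phenyl]-2,3-dihydrobenzofuran-5-yl]methoxy}-5-chloro-3-methoxyphenyl]-2-diazoacetate | COc1cc([C@H]2Oc3c(OC)cc(COc4c(OC)cc(Cl)cc4C(=[N+]=[N-])C(=O)OC)cc3[C@@H]2CO[Si](C)(C)C(C)(C)C)ccc1OCOC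
F11 | step 11 | methyl (2S,3R)-2-[(2S,3R)-3-{[(tert-butyldimethylsilyl)oxy]methyl}-7-methoxy-2-[3-methoxy-4-(methoxymethoxy)phenyl]-2,3-dihydrobenzofuran-5-yl]-5-chloro-7-methoxy-2,3-dihydrobenzofuran-3-carboxylate (cis ring E) | COc1cc([C@H]2Oc3c(OC)cc([C@H]4Oc5c(OC)cc(Cl)cc5[C@H]4C(=O)OC)cc3[C@@H]2CO[Si](C)(C)C(C)(C)C)ccc1OCOC
F12 | step 11 | methyl (2S,3S)-2-[(2S,3R)-3-{[(tert-butyldimethylsilyl)oxy]methyl}-7-methoxy-2-[3-methoxy-4-(methoxymethoxy)phenyl]-2,3-dihydrobenzofuran-5-yl]-5-chloro-7-methoxy-2,3-dihydrobenzofuran-3-carboxylate (trans ring E) | COc1cc([C@H]2Oc3c(OC)cc([C@H]4Oc5c(OC)cc(Cl)cc5[C@@H]4C(=O)OC)cc3[C@@H]2CO[Si](C)(C)C(C)(C)C)ccc1OCOC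
F13 | step 11 | [(2S,3R)-2-[(2S,3R)-3-{[(tert-butyldimethylsilyl)oxy]methyl}-7-methoxy-2-[3-methoxy-4-(methoxymethoxy)phenyl]-2,3-dihydrobenzofuran-5-yl]-5-chloro-7-methoxy-2,3-dihydrobenzofuran-3-yl]methanol | COc1cc([C@H]2Oc3c(OC)cc([C@H]4Oc5c(OC)cc(Cl)cc5[C@@H]4CO)cc3[C@@H]2CO[Si](C)(C)C(C)(C)C)ccc1OCOC
F14 | step 6 | (2R,3S)-3-allyl-5-chloro-7-methoxy-2-[3-methoxy-4-(methoxymethoxy)phenyl]-2,3-dihydrobenzofuran (cis) | COc1cc([C@@H]2Oc3c(OC)cc(Cl)cc3[C@@H]2CC=C)ccc1OCOC
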